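If a chain grows for as long as it has lived, its length is one unit plus its net growth rate times its age, so I asked how old the chains were.

| setting | spring | dawn |
|---|---|---|
| free monomer | 0.078 M | 0.25 M |
| pre-initiator | 4.8 mM | 4.8 mM |
| time | 1.5 min | 1.5 min |

    free monomer + initiator → living end + monomer in chains (k1 = 3.6 /M/s)
    free monomer + living end → monomer in chains + living end, rate k2*[living end]*[free monomer] (k2 = 1.7 /M/s)
    monomer in chains + living end → free monomer + living end, rate k3*[living end] as long as [monomer in chains] is above zero (k3 = 0.025 /s)
    pre-initiator → initiator (k4 = 0.0022 /s)

- the average divides the monomer in chains by the number of chains begun, living and dead together
- run time (spring): 1.5 min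

1. which of the two ends with the longer chains by the average number of monomer units in a chain (chains begun, living or dead) ("neither" if they lie within 10 %) (spring / dawn / neither)
2. average number of monomer units in a chain (chains begun, living or dead) at the end, spring
3. average number of monomer units in a chain (chains begun, living or dead) at the end, dawn

I took the net gain per living end, g, as the growth constant times c(free monomer), less the constant of the back step. With c(free monomer) held at its charge, that made 0.108 /s in spring and 0.400 /s at dawn.

I started from two extreme flasks. With every chain begun at the first moment, the lengths were 10.7 in spring and 37.0 at dawn; with every chain begun at the last moment, the length was one unit. The real flasks lay between. In spring the initiator's half-life by step 1, with the charges as they stood at the start, was 2.5 s against 5.25 min for the pre-initiator, so I treated the release as the rate-limiting step and let chains begin as it went. I worked with the fraction of pre-initiator left, the same in both flasks: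

f = 82.0 %

From it came a, the average time a chain had been growing at the end:

a = 90 s / (1 − f) − 455 s = 46.5 s

This mean age of a chain was about half of the run.

length = 1 + g·a: spring 6.00, dawn 19.6

My dawn length bound 6.76 % of the charged free monomer, so holding c(free monomer) at its charge put my figures on the high side.

The forecast chose dawn, with 5.6 (5.2 to 6) for spring and 18.7 (17.5 to 20) for dawn, on the ground that “chain starts are set by the slow pre-initiator release”. Its dawn value stood lower than mine.

The simulation gave dawn, with 5.63 in spring and 18.7 at dawn.

At dawn, at 1.50 min, monomer in chains was made 16.3 times faster than it was used up, each step taken net. Dawn's half-life of free monomer by growth was then 8.0 min, longer than the run, and 94 % of the charged free monomer remained. Dawn's length, read through the mean age, gave a net gain of 0.381 /s per end. The neighbour of dawn charged with 0.062 M of free monomer had g = 0.0804 /s, so the mean age gave 4.74, and that flask reached 4.42.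

Its constants were set for the occasion.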